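## Retrosynthetic overview
1. Cut O1–C8a, C7–C8 and C4a–C5 together. This gives (R)-1-(3,5-dimethoxyphenyl)hex-5-yn-1-ol and prenylmalonyl dichloride; the two minus 2 HCl equal the target, with no redox change.
2. Ring order: ring B is bought. Ring C closes first by 6-exo-dig O–H addition to the alkyne. Ring A is then built in the same flask on the resulting enol ether (C8=C8a–C4a) by double C-acylation with the C7–C6(prenyl)–C5 unit.
3. The prenyl group sits on the central carbon of a symmetrical C3 dielectrophile, so it can only end up between the two phenols (C6), never at C8.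
4. C2 is set by asymmetric transfer hydrogenation of the aryl ketone made from 3,5-dimethoxyphenyl Grignard and hex-5-ynenitrile. Its C–O bond is never broken afterwards.
5. The dichloride comes from diethyl malonate and prenyl bromide (alkylation/saponification, then oxalyl chloride).

Assumption: flavan numbering (O1, C2, C3, C4, C4a, C5–C8, C8a) is used for these atoms in open-chain precursors too, and the descriptor at C2 in the given SMILES reads as R.

## Route

Step 1
Reactants: 1 1-bromo-3,5-dimethoxybenzene; 2 hex-5-ynenitrile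
Product: 5 1-(3,5-dimethoxyphenyl)hex-5-yn-1-one, via Grignard reagent 3 (not isolated), via bis(bromomagnesium) ketimide 4 (not isolated)
Conditions: 1 (2.3 equiv), Mg, THF, reflux; 2 (1.0 equiv), 0 → 60 °C; 2 M HCl, rt
Reagents that add atoms: water, O (carbonyl oxygen of 5); magnesium, [Mg] (only in 3 and 4)
Why: Grignard addition to a nitrile stops at the N-magnesio ketimide, which takes no second aryl group and gives the ketone only on acidic hydrolysis; the first equivalent of 3 is spent on the acetylenic C–H, which is restored on work-up.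

Step 2
Reactants: 5 1-(3,5-dimethoxyphenyl)hex-5-yn-1-one
Product: 6 (1R)-1-(3,5-dimethoxyphenyl)hex-5-yn-1-ol
Conditions: RuCl[(R,R)-TsDPEN](p-cymene) (1 mol %), HCO2H/Et3N (5:2), 30 °C
Reagents that add atoms: none
Why: In this Noyori–Ikariya asymmetric transfer hydrogenation the (R,R)-TsDPEN ruthenium hydride passes H−/H+ through a six-membered outer-sphere transition state, where the C–H/π contact between cymene and the aryl ring exposes the Si face of the ketone, so the (R)-alcohol forms (about 95 % ee or better expected) and the remote non-polar alkyne is left alone.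

Step 3
Reactants: 7 diethyl malonate; 8 prenyl bromide (1-bromo-3-methylbut-2-ene)
Product: 10 2-(3-methylbut-2-en-1-yl)propanedioic acid (prenylmalonic acid), via diethyl prenylmalonate 9 (not isolated)
Conditions: 7 (1.2 equiv), NaOEt, EtOH, 0 °C → rt; KOH, H2O, reflux; HCl, 0 °C; recrystallise (toluene)
Reagents that add atoms: potassium hydroxide, [K+].[OH-] (one oxygen of each CO2H)
Why: In this malonic ester synthesis the soft malonate anion displaces bromide at the primary carbon (SN2, not SN2'), hydroxide then cleaves both esters, cold acidification avoids decarboxylation, recrystallisation removes malonic and diprenylmalonic acids, and no stereocentre is formed.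

Step 4
Reactants: 10 prenylmalonic acid
Product: 11 2-(3-methylbut-2-en-1-yl)propanedioyl dichloride (prenylmalonyl dichloride)
Conditions: (COCl)2 (2.4 equiv), DMF (2 mol %), CH2Cl2, 0 °C → rt; evaporate, use crude the same day
Reagents that add atoms: oxalyl chloride, O=C(Cl)C(=O)Cl (both Cl)
Why: Acid chloride formation through the Vilsmeier-type chloroiminium salt runs at or below room temperature, where the by-products leave as gases, the malonyl unit does not decarboxylate and the trisubstituted alkene is not hydrochlorinated; the central carbon carries two identical COCl groups and is not a stereocentre.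

Step 5
Reactants: 6 (1R)-1-(3,5-dimethoxyphenyl)hex-5-yn-1-ol; 11 prenylmalonyl dichloride
Product: 15 (2R)-2-(3,5-dimethoxyphenyl)-6-(3-methylbut-2-en-1-yl)-3,4-dihydro-2H-chromene-5,7-diol, via exocyclic enol ether 12 (not isolated), via keto acid chloride 13 (not isolated), via dienylketene 14 (not isolated)
Conditions: (Ph3P)AuNTf2 (2 mol %), 4 Å MS, CH2Cl2 (0.03 M), rt until 6 is consumed; 2,6-di-tert-butylpyridine (5 mol %), 11 (1.05 equiv), −30 °C → rt, N2 sweep; NaHCO3 aq
Reagents that add atoms: none
Why: Proposed new method: monovalent gold triggers a 6-exo-dig hydroalkoxylation that closes ring C as enol ether 12 without touching the C2–O bond (R retained); 12 is C-acylated at its methylene carbon (C8) by one COCl of 11 to give 13; loss of HCl from this β-keto acid chloride plus enolisation gives dienylketene 14, whose 6π electrocyclisation (bond C4a–C5) and tautomerisation close and aromatise ring A; because 11 is symmetrical and carries the prenyl group on its central carbon, only the 6-prenyl isomer can arise; the hindered pyridine buffers the HNTf2 that chloride frees from the gold salt; the closest known reaction types are the Effenberger cyclisation of enol ethers with malonyl dichloride, one-pot trapping of gold-generated exocyclic enol ethers, and the dienylketene closure that ends a Danheiser benzannulation.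

## Compound list
1 | 1-bromo-3,5-dimethoxybenzene | COc1cc(Br)cc(OC)c1 | starting material
2 | hex-5-ynenitrile | C#CCCCC#N | starting material
3 | (3,5-dimethoxyphenyl)magnesium bromide | COc1cc([Mg]Br)cc(OC)c1 | intermediate
4 | bis(bromomagnesium) salt of 1-(3,5-dimethoxyphenyl)hex-5-yn-1-imine (N–MgBr ketimide, C≡C–MgBr acetylide) | COc1cc(OC)cc(C(CCCC#C[Mg]Br)=N[Mg]Br)c1 | intermediate
5 | 1-(3,5-dimethoxyphenyl)hex-5-yn-1-one | COc1cc(OC)cc(C(=O)CCCC#C)c1 | intermediate
6 | (1R)-1-(3,5-dimethoxyphenyl)hex-5-yn-1-ol | COc1cc(OC)cc([C@H](O)CCCC#C)c1 | intermediate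
7 | diethyl malonate | CCOC(=O)CC(=O)OCC | starting material
8 | prenyl bromide (1-bromo-3-methylbut-2-ene) | CC(C)=CCBr | starting material
9 | diethyl 2-(3-methylbut-2-en-1-yl)propanedioate | CCOC(=O)C(CC=C(C)C)C(=O)OCC | intermediate
10 | 2-(3-methylbut-2-en-1-yl)propanedioic acid | CC(C)=CCC(C(=O)O)C(=O)O | intermediate
11 | 2-(3-methylbut-2-en-1-yl)propanedioyl dichloride | CC(C)=CCC(C(=O)Cl)C(=O)Cl | intermediate
12 | (2R)-2-(3,5-dimethoxyphenyl)-6-methylideneoxane | COc1cc(OC)cc([C@H]2CCCC(=C)O2)c1 | intermediate
13 | 2-{2-[(6R)-6-(3,5-dimethoxyphenyl)oxan-2-ylidene]acetyl}-5-methylhex-4-enoyl chloride (epimers at the malonyl CH, alkene geometry not fixed) | COc1cc(OC)cc([C@H]2CCCC(=CC(=O)C(CC=C(C)C)C(=O)Cl)O2)c1 | intermediate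
14 | 4-[(2R)-2-(3,5-dimethoxyphenyl)-3,4-dihydro-2H-pyran-6-yl]-3-hydroxy-2-(3-methylbut-2-en-1-yl)buta-1,3-dien-1-one (enol geometry tautomerically mobile) | COc1cc(OC)cc([C@H]2CCC=C(C=C(O)C(CC=C(C)C)=C=O)O2)c1 | intermediate
15 | (2R)-2-(3,5-dimethoxyphenyl)-6-(3-methylbut-2-en-1-yl)-3,4-dihydro-2H-chromene-5,7-diol | COc1cc(OC)cc([C@H]2CCc3c(cc(O)c(CC=C(C)C)c3O)O2)c1 | target

## Count and risks
Total steps: 5. Longest linear sequence: 3 (steps 1, 2, 5 or steps 3, 4, 5).

**Most likely to fail: step 5.**
- The second C-acylation may lose to chloride opening of the acylated oxocarbenium ion at benzylic C2, which would end in a 4-hydroxy-2-pyrone.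
- It may also lose to oligomerisation, or HCl may attack the prenyl group. A first yield of 30–45 % would already be good.
- The fallback sets out from 9 and 6 and comes back at 15. It closes ring A under base in separate stages.
- 9 is isolated by distillation and half-saponified (KOH 1.0 equiv, EtOH) to monoethyl prenylmalonate F1. Oxalyl chloride converts this into ethyl 2-(chlorocarbonyl)-5-methylhex-4-enoate F2.
- 6 is cyclised with (Ph3P)AuNTf2 via 12 and isomerised with a trace of camphorsulfonic acid to the endocyclic enol ether (2R)-2-(3,5-dimethoxyphenyl)-6-methyl-3,4-dihydro-2H-pyran F3.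
- F3 is acylated at C4a by F2 (pyridine, CH2Cl2, 0 °C) to the vinylogous ester ethyl 2-{[(2R)-2-(3,5-dimethoxyphenyl)-6-methyl-3,4-dihydro-2H-pyran-5-yl]carbonyl}-5-methylhex-4-enoate F4.
- LiN(SiMe3)2 (3.2 equiv, THF, −78 °C → rt) deprotonates the β-keto ester and then the vinylogous C8 methyl group. The dianion closes ring A by a vinylogous Dieckmann (polyketide-type Claisen) condensation on the ethyl ester, giving 15 after acidification.

**Second: step 4.**
- 11 may take up HCl at the trisubstituted alkene, or lose HCl to a chlorocarbonylketene that dimerises on concentration.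
- The fallback sets out from 6 and comes back at 15. It carries a terminal allyl group, which is inert to HCl, through all the acid chloride chemistry and turns it into prenyl last.
- Commercial allylmalonic acid and oxalyl chloride give distillable allylmalonyl dichloride F5.
- With 6 under the conditions of step 5, this passes through 12, the allyl keto acid chloride F6 and the allyl dienylketene F7 to (2R)-6-allyl-2-(3,5-dimethoxyphenyl)-3,4-dihydro-2H-chromene-5,7-diol F8.
- Olefin cross-metathesis of F8 with excess 2-methylbut-2-ene gives 15 (second-generation Grubbs catalyst, RuCl2(=CHPh)(PCy3)(H2IMes), CH2Cl2, 40 °C).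

**Third: step 1.**
- α-Deprotonation of the nitrile, or poor solubility of the magnesium acetylide, may cut the yield.
- The fallback sets out from 3 and comes back at 5. It replaces nitrile addition by acyl substitution.
- Commercial hex-5-ynoic acid is coupled with MeNHOMe·HCl (carbonyldiimidazole, CH2Cl2) to N-methoxy-N-methylhex-5-ynamide F9.
- 3 (2.2 equiv, THF, −20 → 0 °C) adds once to give the chelated tetrahedral magnesium adduct F10, which collapses to 5 only on acidic quench.

## Further compounds
F1 | step 5 | 2-(ethoxycarbonyl)-5-methylhex-4-enoic acid (monoethyl prenylmalonate, racemic) | CCOC(=O)C(CC=C(C)C)C(=O)O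
F2 | step 5 | ethyl 2-(chlorocarbonyl)-5-methylhex-4-enoate (racemic) | CCOC(=O)C(CC=C(C)C)C(=O)Cl
F3 | step 5 | (2R)-2-(3,5-dimethoxyphenyl)-6-methyl-3,4-dihydro-2H-pyran | COc1cc(OC)cc([C@H]2CCC=C(C)O2)c1
F4 | step 5 | ethyl 2-{[(2R)-2-(3,5-dimethoxyphenyl)-6-methyl-3,4-dihydro-2H-pyran-5-yl]carbonyl}-5-methylhex-4-enoate (epimers at the malonyl CH) | COc1cc(OC)cc([C@H]2CCC(C(=O)C(CC=C(C)C)C(=O)OCC)=C(C)O2)c1
F5 | step 4 | 2-(prop-2-en-1-yl)propanedioyl dichloride (allylmalonyl dichloride) | C=CCC(C(=O)Cl)C(=O)Cl
F6 | step 4 | 2-{2-[(6R)-6-(3,5-dimethoxyphenyl)oxan-2-ylidene]acetyl}pent-4-enoyl chloride | COc1cc(OC)cc([C@H]2CCCC(=CC(=O)C(CC=C)C(=O)Cl)O2)c1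
F7 | step 4 | 4-[(2R)-2-(3,5-dimethoxyphenyl)-3,4-dihydro-2H-pyran-6-yl]-3-hydroxy-2-(prop-2-en-1-yl)buta-1,3-dien-1-one | COc1cc(OC)cc([C@H]2CCC=C(C=C(O)C(CC=C)=C=O)O2)c1
F8 | step 4 | (2R)-6-allyl-2-(3,5-dimethoxyphenyl)-3,4-dihydro-2H-chromene-5,7-diol | COc1cc(OC)cc([C@H]2CCc3c(cc(O)c(CC=C)c3O)O2)c1
F9 | step 1 | N-methoxy-N-methylhex-5-ynamide | CON(C)C(=O)CCCC#C
F10 | step 1 | bromomagnesium 1-(3,5-dimethoxyphenyl)-1-[methoxy(methyl)amino]hex-5-yn-1-olate, acetylide also as C–MgBr (racemic) | COc1cc(OC)cc(C(O[Mg]Br)(CCCC#C[Mg]Br)N(C)OC)c1
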